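**Retrosynthetic overview**
- The four formyl groups come off last (four-fold Vilsmeier formylation of a pentahydroxy 2-arylchroman), and the C2–aryl bond is cut back to a chroman-2-ol plus phloroglucinol, joined through the cyclic oxocarbenium ion with the aryl entering trans to the C3 isopropyl.
- The chroman-2-ol comes from a (3R,4R)-3-isopropyl-4-isobutyl-dihydrocoumarin, itself from demethylative lactonisation of a 2-isopropyl-3-aryl acid; this closes the pyran ring, both aromatic rings being bought.
- Key step: Ireland–Claisen [3,3] rearrangement of an (S,E)-4-aryl-but-3-en-2-yl isovalerate forms the C3–C4 bond and both stereocentres by 1,3-chirality transfer from the carbinol carbon.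
- The propenyl group left by the rearrangement becomes the isobutyl group by cross-metathesis with 2-methyl-2-butene and hydrogenation.
- The allylic ester comes from 2-iodo-1,3,5-trimethoxybenzene and (S)-but-3-yn-2-ol by Sonogashira coupling, trans-reduction and acylation.

Assumption: (S)-but-3-yn-2-ol is taken as an inexpensive commercial enantiopure building block (sold in both enantiomeric forms); compounds are numbered in the order of the forward route.

**Step 1**
Reactants: 1, 2-iodo-1,3,5-trimethoxybenzene; 2, (S)-but-3-yn-2-ol
Product: 3, (S)-4-(2,4,6-trimethoxyphenyl)but-3-yn-2-ol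
Conditions: PdCl2(PPh3)2 (3 mol%), CuI (5 mol%), Et3N/THF, 60 °C
Reagents that add atoms: (S)-but-3-yn-2-ol (2), C[C@H](O)C#C
Why: Sonogashira coupling of the aryl iodide with the terminal alkyne; the bought carbinol stereocentre is not involved.

**Step 2**
Reactants: 3
Product: 4, (S,E)-4-(2,4,6-trimethoxyphenyl)but-3-en-2-ol
Conditions: Red-Al (2.5 equiv), THF, 0 °C → rt; Rochelle salt work-up; Et3N-deactivated silica
Reagents that add atoms: none
Why: Alkoxide-directed trans-hydroalumination of the propargylic alcohol gives only the E-alkene and leaves the carbinol centre untouched.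

**Step 3**
Reactants: 4; 5, 3-methylbutanoic (isovaleric) anhydride
Product: 6, (S,E)-4-(2,4,6-trimethoxyphenyl)but-3-en-2-yl 3-methylbutanoate
Conditions: Et3N, DMAP (cat.), CH2Cl2, 0 °C; base-washed work-up, used promptly
Reagents that add atoms: isovaleric anhydride (5), CC(C)CC(=O)OC(=O)CC(C)C
Why: DMAP-catalysed O-acylation under non-acidic conditions (the electron-rich cinnamyl-type carbinol ionises with acid) proceeds with retention because the C–O bond is not broken.

**Step 4 (key step)**
Reactants: 6
Product: 7, (2R,3R,E)-2-isopropyl-3-(2,4,6-trimethoxyphenyl)hex-4-enoic acid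
Conditions: LDA (1.2 equiv), THF, −78 °C; TMSCl/Et3N, −78 °C → rt → 50 °C; dilute aqueous acid work-up
Reagents that add atoms: none (the silyl group is lost on work-up)
Why: Ireland–Claisen [3,3] rearrangement: the kinetic enolate (isopropyl cis to the allylic oxygen) reacts through a chair with the carbinol methyl equatorial, so suprafacial C–C bond formation converts the (S) C–O centre into the (2R,3R) anti pair (the future 3,4-trans C3/C4) and an E-propenyl group.

**Step 5**
Reactants: 7; 8, 2-methylbut-2-ene
Product: 9, (2R,3R)-2-isopropyl-5-methyl-3-(2,4,6-trimethoxyphenyl)hex-4-enoic acid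
Conditions: Hoveyda–Grubbs II (5–10 mol%), 2-methyl-2-butene/CH2Cl2, 40 °C, sealed tube
Reagents that add atoms: 2-methylbut-2-ene (8), CC=C(C)C
Why: Olefin cross-metathesis exchanges the ethylidene terminus for isopropylidene (the free acid is tolerated) and does not touch either stereocentre.

**Step 6**
Reactants: 9
Product: 10, (2R,3R)-2-isopropyl-5-methyl-3-(2,4,6-trimethoxyphenyl)hexanoic acid
Conditions: H2 (3 atm), 10% Pd/C, EtOAc, rt
Reagents that add atoms: none
Why: Catalytic hydrogenation of the trisubstituted alkene gives the isobutyl side chain with no effect on the stereocentres.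

**Step 7**
Reactants: 10
Product: 11, (3R,4R)-5,7-dihydroxy-4-isobutyl-3-isopropylchroman-2-one
Conditions: BBr3 (5 equiv), CH2Cl2, −78 °C → rt; H2O; then TsOH (cat.), PhMe, 60 °C
Reagents that add atoms: none
Why: Lewis-acid ether cleavage frees the three phenols and either equivalent ortho-OH lactonises onto the acid to give the trans-dihydrocoumarin (trans is also the thermodynamic C3 configuration).

**Step 8**
Reactants: 11
Product: 12, (3R,4R)-4-isobutyl-3-isopropylchroman-2,5,7-triol (lactol, mixture at C2)
Conditions: DIBAL-H (3.5 equiv), THF/PhMe, −78 °C; Rochelle salt work-up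
Reagents that add atoms: none
Why: Low-temperature DIBAL half-reduction of a dihydrocoumarin stops at the cyclic hemiacetal (two equivalents are consumed by the phenols); C3 and C4 are untouched.

**Step 9**
Reactants: 12; 13, phloroglucinol (anhydrous, 6 equiv)
Product: 14, (2R,3R,4R)-4-isobutyl-3-isopropyl-2-(2,4,6-trihydroxyphenyl)chroman-5,7-diol
Conditions: Sc(OTf)3 (10 mol%), MeCN, 0 °C → rt
Reagents that add atoms: phloroglucinol (13), Oc1cc(O)cc(O)c1
Why: Friedel–Crafts C-arylation of the chroman-2-yl oxocarbenium ion by excess phloroglucinol occurs anti to the adjacent C3 isopropyl, and reversible C2–O ionisation of the electron-rich product converges on the 2,3-trans isomer, setting C2 as R.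

**Step 10**
Reactants: 14; 15, N,N-dimethylformamide
Product: 16, sideroxylonal C, (2R,3R,4R)
Conditions: POCl3 (10 equiv), DMF (12 equiv), EtOAc/MeCN, 0 °C → rt; then H2O, 50 °C
Reagents that add atoms: DMF (15), CN(C)C=O (formyl carbon); water, O (formyl oxygen on iminium hydrolysis)
Why: Vilsmeier–Haack formylation fills the only two free positions on each phloroglucinol-type ring (C6/C8 and C3′/C5′), as in the diformylation of phloroglucinol itself, and no stereocentre is involved.

**Compound list**
1 | 2-iodo-1,3,5-trimethoxybenzene | COc1cc(OC)c(I)c(OC)c1 | starting material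
2 | (S)-but-3-yn-2-ol | C[C@H](O)C#C | starting material
3 | (S)-4-(2,4,6-trimethoxyphenyl)but-3-yn-2-ol | C[C@H](O)C#Cc1c(OC)cc(OC)cc1OC | intermediate
4 | (S,E)-4-(2,4,6-trimethoxyphenyl)but-3-en-2-ol | C[C@H](O)/C=C/c1c(OC)cc(OC)cc1OC | intermediate
5 | 3-methylbutanoic anhydride | CC(C)CC(=O)OC(=O)CC(C)C | starting material
6 | (S,E)-4-(2,4,6-trimethoxyphenyl)but-3-en-2-yl 3-methylbutanoate | C[C@H](OC(=O)CC(C)C)/C=C/c1c(OC)cc(OC)cc1OC | intermediate
7 | (2R,3R,E)-2-isopropyl-3-(2,4,6-trimethoxyphenyl)hex-4-enoic acid | OC(=O)[C@H](C(C)C)[C@@H](/C=C/C)c1c(OC)cc(OC)cc1OC | intermediate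
8 | 2-methylbut-2-ene | CC=C(C)C | starting material
9 | (2R,3R)-2-isopropyl-5-methyl-3-(2,4,6-trimethoxyphenyl)hex-4-enoic acid | OC(=O)[C@H](C(C)C)[C@@H](C=C(C)C)c1c(OC)cc(OC)cc1OC | intermediate
10 | (2R,3R)-2-isopropyl-5-methyl-3-(2,4,6-trimethoxyphenyl)hexanoic acid | OC(=O)[C@H](C(C)C)[C@@H](CC(C)C)c1c(OC)cc(OC)cc1OC | intermediate
11 | (3R,4R)-5,7-dihydroxy-4-isobutyl-3-isopropylchroman-2-one | CC(C)C[C@H]1c2c(O)cc(O)cc2OC(=O)[C@@H]1C(C)C | intermediate
12 | (3R,4R)-4-isobutyl-3-isopropylchroman-2,5,7-triol | CC(C)C[C@H]1c2c(O)cc(O)cc2OC(O)[C@@H]1C(C)C | intermediate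
13 | phloroglucinol | Oc1cc(O)cc(O)c1 | starting material
14 | (2R,3R,4R)-4-isobutyl-3-isopropyl-2-(2,4,6-trihydroxyphenyl)chroman-5,7-diol | CC(C)C[C@H]1c2c(O)cc(O)cc2O[C@@H](c2c(O)cc(O)cc2O)[C@@H]1C(C)C | intermediate
15 | N,N-dimethylformamide | CN(C)C=O | starting material (formyl source)
16 | sideroxylonal C | CC(C)C[C@H]1c2c(O)c(C=O)c(O)c(C=O)c2O[C@@H](c2c(O)c(C=O)c(O)c(C=O)c2O)[C@@H]1C(C)C | target

**Totals**
Total steps: 10. Longest linear sequence: 10 (1 → 16).

**Three steps most likely to fail, with fallbacks**
1. Step 10 (four-fold formylation): 14 carries an acid-labile C2–aryl bond, so incomplete formylation or C2 ionisation/retro-Friedel–Crafts is possible. Fallback: bring ring B in already formylated by condensing lactol 12 with 2,4-diformylphloroglucinol (Knoevenagel to the o-quinone methide, then intramolecular phenol oxa-Michael closure to the 2,3-trans chroman), leaving only diformylation of ring A on an acid-stable substrate.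
2. Step 5 (cross-metathesis): the propenyl group sits next to a very congested benzylic carbon and may not turn over. Fallback: cleave the alkene (OsO4/NaIO4) to the aldehyde, olefinate with isopropylidenetriphenylphosphorane, then hydrogenate as in step 6.
3. Step 9 (Friedel–Crafts with free phenols): the lactol may oligomerise through its own A ring, or phloroglucinol may add twice. Fallback: run the endgame in the methyl-ether series — mono-demethylative lactonisation of 10 to the 5,7-dimethoxy lactone, DIBAL, BF3-mediated arylation with 1,3,5-trimethoxybenzene, Rieche formylation (Cl2CHOMe/TiCl4), then global BBr3 demethylation.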